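If each Q takes one G with it, ask first what the end state of the flask must be, and only then how fast it is approached.

| flask | X | Q | G | E | remark | time |
|---|---|---|---|---|---|---|
| delta | 0.012 M | 0.50 equiv | 1.1 equiv | 1 mol% | the very flask that is asked about, followed so far |  |
| theta | 0.012 M | 0.34 equiv | 1.1 equiv | 1 mol% | run made earlier |  |
| flask | 0.012 M | 0.500 equiv | 1.10 equiv | 1 mol% |  | 8.0 d |

| run | time / d | D / % | X / % |
|---|---|---|---|
| delta | 2.00 | 31.7 | 66.9 |
| delta | 2.08 | 32.7 | 66.4 |
| delta | 2.50 | 37.2 | 62.0 |
| theta | 2.08 | 40.8 | 58.8 |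
| theta | 2.50 | 45.4 | 53.8 |
| theta | 3.00 | 49.9 | 50.6 |
| theta | 4.00 | 57.2 | 43.1 |
| theta | 5.00 | 61.1 | 38.4 |
| theta | 6.00 | 64.7 | 34.2 |
| theta | 8.00 | 69.9 | 30.5 |

(readings scatter by 0.5 percentage points)

* time, not beyond 8.0 d, at which the flask holds most D
* the amount of D, in percent of the X charged, at that time
* the first time at which D reaches 17%, in the same percent, in d

- the analysis behind the earlier runs scatters by 0.5 percentage points, standard deviation

Hold two amounts against each other, as my own assumption: the G that stays once Q has had its share, and the X charged. Call their ratio the room, the ceiling on D with G as limiting reagent of what remains: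

delta and the flask: 60.0%
theta: 76.0%

Now divide the readings by the room. At 2.08 d delta has filled 54.5% of its room and theta 53.7% of its own; at 2.50 d they stand at 62.0% and 59.7%. So take the filling as shared between the runs at equal times, and since D in theta still climbs from 64.7% to 69.9% at its last reading, put the maximum at the limit of 8.0 d:

filling of theta at 8.00 d: 92.0%
D in the flask at 8.0 d: room × filling = 55.2%

The forecast differs from this reckoning, with 8 d, 64.5% and 0.9 d, on the ground that “Scaling time, delta at 8 d corresponds to theta at about 5.8 d”; its D stands above the room.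

The simulation gives 8.00 d, 55.9% and 0.826 d.

    X + E ⇌ J (K = 180 M⁻¹, k = 1.80 M⁻¹ s⁻¹)
    G + J → E + D (k = 0.0590 M⁻¹ s⁻¹)
    Q + E ⇌ L (K = 510 M⁻¹, k = 13.0 M⁻¹ s⁻¹)
    G + L → E + Z (k = 0.970 M⁻¹ s⁻¹)

In the flask [Z] stands at 0.00599 M by 0.800 d, which is 50.0% of the X charged, and at 80.0 d the flask holds D at 60.0% with G at 0% and X at 39.5%. Carry the room to the neighbouring flask, charged with 0.300 equiv of Q and otherwise like the flask: its room is 80.0%, and the filling of theta makes that 73.6% of D. The simulated neighbouring flask holds 72.4% of D at 8.00 d, with 6.9% of its G and 27% of its X left.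

(The runs were generated by integration from invented constants, noise included.)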